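- At early times the alpha run does little: it shows 2.0% of its charge as single product after 3.00 h. The step starting material + partner -> single product needs partner, and at the start none of the solid reagent is in solution.

| setting | alpha | eta | delta | flask |
|---|---|---|---|---|
| starting material | 2 M | 2 M | 1 M | 2.0 M |
| solid reagent | 0.67 equiv | 1.5 equiv | 1 equiv | 1.00 equiv |
| remark | run made earlier | run made earlier | run made earlier |  |
| time |  |  |  | 20 h |

| run | time / h | single product / % |
|---|---|---|
| alpha | 3.00 | 2.0 |
| alpha | 8.00 | 8.4 |
| alpha | 15.0 | 18.7 |
| alpha | 25.0 | 32.2 |
| eta | 3.00 | 1.6 |
| eta | 8.00 | 7.8 |
| eta | 15.0 | 18.6 |
| eta | 25.0 | 32.0 |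
| delta | 2.00 | 0.9 |
| delta | 4.00 | 2.6 |
| delta | 10.0 | 11.9 |
| delta | 25.0 | 36.0 |

(scatter of a reading: 0.3 percentage points)

1. how much single product there is at 20 h, in percent of the starting material charged
2. concentration of partner in solution at 10 h, in percent of saturation
3. the change that raises the amount of single product at 20 h, in percent of the starting material charged most ("none" if none brings more than 2 percentage points) (oak / maple / none)
4. amount of single product at 20 h, in percent of the starting material charged, after maple

- oak: doubling the dissolution coefficient of the solid reagent, all else as stated
- maple: doubling the solubility of the solid reagent, all else as stated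

- solid reagent is a solid; its amount is given per volume of the solution
- reactions considered so far: starting material + partner -> single product; partner + single product -> bis adduct; starting material + partner -> other mono adduct; partner + other mono adduct -> bis adduct; solid reagent <-> partner
- at the start none of the solid reagent is in solution

- Counted in fractions of the charge, the rate of that step is its rate constant times partner times the fraction of starting material left. I froze that product, reading partner as near a quasi-steady state, dissolving about as fast as it reacts, while the fraction left falls slowly.
- The readings allow this: the alpha run climbs 0.0147 /h from 8.00 h to 15.0 h, and the alpha and eta runs together climb 0.0135 /h from 15.0 h to 25.0 h. I carried this second figure as the frozen slope, the fraction of the charge turned into single product each hour once the lag is over.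
- The amount of solid barely shows: with 0.67 equiv and 1.5 equiv the runs differ at 25.0 h by 0.2 percentage points, less than the scatter of 0.3 points. The flask, with 1.00 equiv, lies between them.
- So I started the flask from the mean of both runs at 15.0 h and added the frozen slope up to 20 h, which gave 25.4%.
- The forecast said 25.7% (24.9% to 26.4%) of single product, above my figure, with partner at 69% of saturation at 10 h, maple as the best change and 43% after maple, holding that “solid loading doesn't matter while solid remains”.
- The flask gave 25.5% of single product at 20 h and partner at 58.1% of saturation at 10 h; maple was best, adding 18 points against 6.8 points for oak, and reached 43.5%.

    starting material + partner → single product (k = 1.30 × 10⁻⁵ /M/s)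
    partner + single product → bis adduct (k = 2.20 × 10⁻⁶ /M/s)
    starting material + partner → other mono adduct (k = 7.00 × 10⁻⁷ /M/s)
    partner + other mono adduct → bis adduct (k = 2.60 × 10⁻⁷ /M/s)
    solid reagent ⇌ partner, rate k5*(cs5 - [partner]) while solid is left; crystals form when [partner] > cs5 (solubility = 0.640 M, k = 4.40 × 10⁻⁵ /s)

- At 20.0 h the flask made partner 1.09 times as fast as it used it up, each step taken net, and the true rate constant times partner times the fraction of starting material left gave 0.0143 /h against the frozen slope of 0.0135 /h. Read at 72.0 h, the same flask held 0% of its solid reagent's charge and 63.0% single product, so from 20 h onward its slope averaged lower than the frozen one, at 0.00720 /h.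

The earlier runs and the new flask are simulated with made-up constants; scatter was added.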